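Time first: the highest reading of target in the teal run stood at 1.50 min, much earlier than the limit of 15 min, so I did not expect that limit to be the number to worry about in the flask.

all flasks: substrate 0.015 M; added ligand 5.3 µM
- teal: enzyme 8.6 µM; run made earlier
- flask: enzyme 5.7 µM; time 15 min

- teal (time / min: target / %, substrate / %): 0.200: 13.8, 76.0; 0.667: 24.6, 49.2; 1.00: 27.3, 39.1; 1.50: 27.7, 30.6; 2.50: 26.3, 20.5; 3.00: 26.2, 17.7

(standard deviation of a reading: 0.3 percentage points)

- the numbers in the tables scatter with a standard deviation of 0.3 percentage points
- no earlier run changes the charge of enzyme; that part of a forecast is a guess

* the moment within 15 min at which there is most target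
* the amount of target, in percent of the substrate charged, at that time
* earliest time at which at least nineteen twentieths of that best amount are there, in min
* latest time at which they still are, in min

So I asked how high the peak would go, and worked with the substrate no longer left. Of what the teal run had lost at 0.200 min, part was target and part had gone elsewhere, which gave 1.35 as the route ratio, my selectivity factor: target formed over the other substrate lost. I scaled the highest teal reading of 27.7% by the target share, which is the ratio over one plus the ratio, taken in the flask against teal.

I tried the choice of reading first: the reading at 0.667 min gave a ratio of 0.939, and the peak came out at 21.9% against 22.8% from the first reading. The enzyme counted more: a ratio indifferent to its charge left the peak at 27.7%, a wider gap than the reading's. No earlier run changed that charge, so I guessed proportion, 5.7 µM against 8.6 µM, with the other loss unchanged, and committed to 22.8% for the flask.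

The forecast gave 27.8% at 10 min, with a window from 6.2 min to 15 min, holding that “changing enzyme only stretches the time axis”.

The flask peaked at 1.49 min with 20.9%, its window running from 0.893 min to 2.58 min.

    enzyme + added ligand ⇌ idle complex (K = 3.83 × 10⁶ /M, k = 1840 /M/s)
    2 substrate → homo dimer (k = 0.309 /M/s)
    substrate + target → side product (k = 0.593 /M/s)
    substrate + enzyme → target + enzyme, rate k4*[substrate]^2.5*[enzyme]/(1 + ([substrate]/Kh4)^2.5) (19.1 mM, k = 1.56 × 10⁶ /M².5/s)

Changing the enzyme charge from teal took the peak down from 27.8% to 20.9%, while changing the time left it at 27.8%. My 22.8% stood above the flask's peak. Scaled to the neighbour flask with 3.4 × 10⁻⁶ M of enzyme, the route ratio became 0.535 and gave a peak of 16.8%, where that neighbour flask gave 13.9%.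

Readings and results come from a simulation from invented constants.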